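The side chain is cut at two bonds, C3–C1' and C2'–O, which turns it back into myrcene: the diene has taken the phloroglucinol ring at its terminal vinyl carbon and an oxygen at the next carbon. The feature exploited is that ring carbon C3 sits ortho to the phenol oxygen on C4; extended by a di-tert-butylsilanol, that oxygen can reach C2' through a temporary seven-membered 1,3,2-dioxasilepine ring. One palladium-catalysed operation on the 3-iodo-4-silanoloxy-2,6-bis(methoxymethoxy)benzophenone and myrcene therefore forms the C–C bond, the C–O bond and the (R) carbinol centre; mild acid and fluoride then free the target.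

Key step: step 5

Locants: the trioxygenated ring is numbered as in benzophenone (C1 carries the benzoyl group, C3 the side chain); the side chain runs from C1' (benzylic CH2) to C8'.

Assumption: for this untested seven-membered closure the sense of induction of a given ligand antipode cannot be assigned beforehand. The enantiomer of the phosphoramidite is chosen in a first trial as the one leading to (R) at C2'.

Step 1
Reactants: 1 2,4,6-trihydroxybenzophenone; 2 di-tert-butylchlorosilane
Product: 3 [4-(di-tert-butylsilyloxy)-2,6-dihydroxyphenyl](phenyl)methanone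
Conditions: imidazole, DMF, 0 °C to rt
Reagents that add atoms: none
Why: Imidazole-promoted O-silylation of a phenol with a bulky chlorosilane should take the 4-hydroxyl, the most acidic one and the only one neither hydrogen-bonded to nor flanked by the benzoyl group, and silylating the symmetric triol first leaves no regiochemical question for the later iodination.

Step 2
Reactants: 3 [4-(di-tert-butylsilyloxy)-2,6-dihydroxyphenyl](phenyl)methanone
Product: 4 [4-(di-tert-butylsilyloxy)-2,6-bis(methoxymethoxy)phenyl](phenyl)methanone
Conditions: NaH, MOMCl, THF, 0 °C to rt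
Reagents that add atoms: chloromethyl methyl ether, COCCl
Why: Williamson-type alkylation of the two sodium phenoxides with chloromethyl methyl ether, in which NaH breaks the hydrogen bond to the carbonyl group and the hindered di-tert-butylsilyl aryl ether with its Si–H bond should survive in THF (DMF is avoided because it promotes aryl silyl ether cleavage).

Step 3
Reactants: 4 [4-(di-tert-butylsilyloxy)-2,6-bis(methoxymethoxy)phenyl](phenyl)methanone
Product: 5 {4-[di-tert-butyl(hydroxy)silyloxy]-2,6-bis(methoxymethoxy)phenyl}(phenyl)methanone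
Conditions: DMDO, acetone, 0 °C
Reagents that add atoms: dimethyldioxirane, CC1(C)OO1
Why: Oxygen insertion of a dioxirane into the Si–H bond, a fast electrophilic oxidation that also works for hindered hydrosilanes, is run before iodine is introduced and at 0 °C should spare acetals, ketone and the trioxygenated ring (an N-halosuccinimide route to the silanol is avoided because it would halogenate this ring).

Step 4
Reactants: 5 {4-[di-tert-butyl(hydroxy)silyloxy]-2,6-bis(methoxymethoxy)phenyl}(phenyl)methanone
Product: 6 {4-[di-tert-butyl(hydroxy)silyloxy]-3-iodo-2,6-bis(methoxymethoxy)phenyl}(phenyl)methanone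
Conditions: NIS (1.05 equiv), MeCN, 0 °C to rt, dark
Reagents that add atoms: N-iodosuccinimide, O=C1CCC(=O)N1I
Why: Electrophilic aromatic iodination of a 1,3,5-trioxygenated ring in which C3 and C5 are equivalent by symmetry, so one equivalent of NIS should give a single mono-iodide under neutral conditions that leave the MOM ethers and the silanol intact.

Step 5
Reactants: 6 {4-[di-tert-butyl(hydroxy)silyloxy]-3-iodo-2,6-bis(methoxymethoxy)phenyl}(phenyl)methanone; 7 myrcene (7-methyl-3-methylideneocta-1,6-diene)
Product: 8 [(4R)-2,2-di-tert-butyl-6,8-bis(methoxymethoxy)-4-(6-methylhepta-1,5-dien-2-yl)-4,5-dihydro-1,3,2-benzodioxasilepin-7-yl](phenyl)methanone (the bis-MOM target with O4 and O2' bridged by di-tert-butylsilylene, (R) at C2')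
Conditions: Pd2(dba)3 [tris(dibenzylideneacetone)dipalladium] (5 mol %), BINOL bis(1-phenylethyl)phosphoramidite (20 mol %; the diastereomer with the axis unlike both amine centres, whichever enantiomer leads to (R) at C2'), Ag2CO3 (1.0 equiv), myrcene (4 equiv), toluene, 60 °C
Reagents that add atoms: none
Why: Proposed new method: the C3–I bond adds oxidatively to the zerovalent palladium–phosphoramidite complex, Ag2CO3 removes iodide and deprotonates the silanol, the cationic arylpalladium inserts the monosubstituted alkene of 7 with aryl transfer to its CH2 terminus (C3–C1' bond), and the tethered silanolate attacks C2' of the resulting pi-allyl complex (C2', C3', exocyclic CH2) on the face opposite palladium, forming C2'–O and returning zerovalent palladium. The closest known reaction type is the palladium-catalysed heteroannulation of 1,3-dienes by o-iodophenols (Larock type, including enantioselective Heck/Tsuji–Trost versions that give 2-isopropenyl dihydrobenzofurans from isoprene), combined with the use of di-tert-butylsilanols as tethered oxygen nucleophiles; the silanol nucleophile in this manifold, the larger ring and its asymmetric control are untested. The single ring closes in a 7-exo mode at the internal allyl terminus to give the 1,3,2-dioxasilepine, attack at the methylene terminus being excluded because it would need a nine-membered ring. C2' is set by the chiral ligand: the two faces of the pi-allyl interconvert through the sigma-allyl form at the unsubstituted CH2 terminus, so the ligand decides which diastereomeric complex undergoes C–O bond formation faster. The step needs regioselective insertion (secured by the least hindered diene terminus, the trisubstituted alkene being inert), oxygen attack by the silanol only (secured by the MOM group on O2, which blocks the five-membered closure by the phenol oxygen) and cyclisation faster than beta-hydride elimination to a Heck triene (favoured by the cationic palladium centre and by the two tert-butyl groups, which hold the Si–O arm over C2').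

Step 6
Reactants: 8 [(4R)-2,2-di-tert-butyl-6,8-bis(methoxymethoxy)-4-(6-methylhepta-1,5-dien-2-yl)-4,5-dihydro-1,3,2-benzodioxasilepin-7-yl](phenyl)methanone
Product: 9 [(4R)-2,2-di-tert-butyl-6,8-dihydroxy-4-(6-methylhepta-1,5-dien-2-yl)-4,5-dihydro-1,3,2-benzodioxasilepin-7-yl](phenyl)methanone
Conditions: HCl (0.3 M in MeOH), 0 °C to rt
Reagents that add atoms: none
Why: Acid-catalysed transacetalisation of the two aryl MOM ethers to methanol, made easy by the flanking carbonyl group, while the acid-stable di-tert-butylsilylene keeps O4 and the allylic C2' oxygen masked, so that neither ionisation at C2' nor cyclisation is expected and the stereocentre is untouched.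

Step 7
Reactants: 9 [(4R)-2,2-di-tert-butyl-6,8-dihydroxy-4-(6-methylhepta-1,5-dien-2-yl)-4,5-dihydro-1,3,2-benzodioxasilepin-7-yl](phenyl)methanone
Product: 10 {2,4,6-trihydroxy-3-[(2R)-2-hydroxy-7-methyl-3-methylideneoct-6-en-1-yl]phenyl}(phenyl)methanone
Conditions: HF·pyridine, pyridine, THF, 0 °C
Reagents that add atoms: none
Why: Fluoride-induced cleavage of both Si–O bonds of the di-tert-butylsilylene (standard silylene removal) frees the C4 phenol and the C2' carbinol without breaking the C2'–O bond, so the (R) configuration is retained.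

Compound list
1 | 2,4,6-trihydroxybenzophenone | O=C(c1ccccc1)c1c(O)cc(O)cc1O | starting material
2 | di-tert-butylchlorosilane | CC(C)(C)[SiH](Cl)C(C)(C)C | starting material
3 | [4-(di-tert-butylsilyloxy)-2,6-dihydroxyphenyl](phenyl)methanone | O=C(c1ccccc1)c1c(O)cc(O[SiH](C(C)(C)C)C(C)(C)C)cc1O | intermediate
4 | [4-(di-tert-butylsilyloxy)-2,6-bis(methoxymethoxy)phenyl](phenyl)methanone | COCOc1cc(O[SiH](C(C)(C)C)C(C)(C)C)cc(OCOC)c1C(=O)c1ccccc1 | intermediate
5 | {4-[di-tert-butyl(hydroxy)silyloxy]-2,6-bis(methoxymethoxy)phenyl}(phenyl)methanone | COCOc1cc(O[Si](O)(C(C)(C)C)C(C)(C)C)cc(OCOC)c1C(=O)c1ccccc1 | intermediate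
6 | {4-[di-tert-butyl(hydroxy)silyloxy]-3-iodo-2,6-bis(methoxymethoxy)phenyl}(phenyl)methanone | COCOc1cc(O[Si](O)(C(C)(C)C)C(C)(C)C)c(I)c(OCOC)c1C(=O)c1ccccc1 | intermediate
7 | myrcene (7-methyl-3-methylideneocta-1,6-diene) | C=CC(=C)CCC=C(C)C | starting material
8 | [(4R)-2,2-di-tert-butyl-6,8-bis(methoxymethoxy)-4-(6-methylhepta-1,5-dien-2-yl)-4,5-dihydro-1,3,2-benzodioxasilepin-7-yl](phenyl)methanone | C=C(CCC=C(C)C)[C@H]1Cc2c(OCOC)c(C(=O)c3ccccc3)c(OCOC)cc2O[Si](C(C)(C)C)(C(C)(C)C)O1 | intermediate
9 | [(4R)-2,2-di-tert-butyl-6,8-dihydroxy-4-(6-methylhepta-1,5-dien-2-yl)-4,5-dihydro-1,3,2-benzodioxasilepin-7-yl](phenyl)methanone | C=C(CCC=C(C)C)[C@H]1Cc2c(O)c(C(=O)c3ccccc3)c(O)cc2O[Si](C(C)(C)C)(C(C)(C)C)O1 | intermediate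
10 | {2,4,6-trihydroxy-3-[(2R)-2-hydroxy-7-methyl-3-methylideneoct-6-en-1-yl]phenyl}(phenyl)methanone | C=C(CCC=C(C)C)[C@H](O)Cc1c(O)cc(O)c(C(=O)c2ccccc2)c1O | target

Total step count: 7. Longest linear sequence: 7 steps (1 to 10).

Steps most likely to fail

Step 5. After insertion, beta-hydride loss from the pi-allyl intermediate may outrun the slow seven-membered C–O closure, or the ligand may give poor facial selectivity at C2'. The fallback uses known chemistry only, sets out from 1 and comes back at 10.
- All three hydroxyls of 1 are alkylated (NaH, MOMCl, DMF) to [2,4,6-tris(methoxymethoxy)phenyl](phenyl)methanone F1, which NIS converts into [3-iodo-2,4,6-tris(methoxymethoxy)phenyl](phenyl)methanone F2.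
- Stille coupling with allyltributylstannane (Pd(PPh3)4, toluene, 100 °C) gives the 3-allyl arene F3, and Lemieux–Johnson cleavage (OsO4 cat., NaIO4, 2,6-lutidine, dioxane–water) gives 2-[3-benzoyl-2,4,6-tris(methoxymethoxy)phenyl]acetaldehyde F4.
- The alkenyl partner, 6-methylhepta-1,5-dien-2-yl trifluoromethanesulfonate F5, is made from commercial 6-methylhept-5-en-2-one by kinetic deprotonation (LDA, THF, −78 °C) and PhNTf2.
- Nozaki–Hiyama–Kishi coupling of F4 with F5 (CrCl2, NiCl2 cat., DMF) gives the racemic allylic alcohol F6, and Dess–Martin oxidation gives the enone 1-[3-benzoyl-2,4,6-tris(methoxymethoxy)phenyl]-7-methyl-3-methylideneoct-6-en-2-one F7.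
- Corey–Bakshi–Shibata reduction with the (S)-methyl oxazaborolidine and catecholborane at −78 °C should give the (R)-alcohol F8. The alkenyl group acts as the large substituent, and the doubly ortho-substituted diaryl ketone is too hindered to compete.
- Methanolic HCl then removes the three MOM groups to give 10.

Step 2. The aryl silyl group may be cleaved or transferred (or hydride lost from silicon) under the strongly basic alkylation, or the hydrogen-bonded hydroxyl may be alkylated incompletely. The fallback sets out from 1 and comes back at 5, and it also bypasses step 3.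
- The acidic 4-hydroxyl is masked as a sulfonate (TsCl 1.0 equiv, Et3N, CH2Cl2, 0 °C) to give 4-benzoyl-3,5-dihydroxyphenyl 4-methylbenzenesulfonate F9.
- With no silicon present, the two remaining hydroxyls are alkylated under standard conditions (NaH, MOMCl, DMF) to 4-benzoyl-3,5-bis(methoxymethoxy)phenyl 4-methylbenzenesulfonate F10.
- KOH in aqueous methanol at 60 °C cleaves the sulfonate to [4-hydroxy-2,6-bis(methoxymethoxy)phenyl](phenyl)methanone F11.
- Silylation with t-Bu2Si(OTf)2 and 2,6-lutidine in CH2Cl2 gives, in the flask, [4-benzoyl-3,5-bis(methoxymethoxy)phenoxy]di-tert-butylsilyl trifluoromethanesulfonate F12, which aqueous NaHCO3 hydrolyses to silanol 5.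

Step 6. Protic acid may partly open the silylene and then ionise or solvolyse the allylic C2'–O bond, or formaldehyde-derived cations may alkylate the electron-rich ring at C5. The fallback sets out from 8 and comes back at 10.
- The acetals are exchanged for silicon under aprotic conditions (TMSOTf, 2,2'-bipyridyl, CH2Cl2, 0 °C), which converts both aryl MOM ethers into [(4R)-2,2-di-tert-butyl-4-(6-methylhepta-1,5-dien-2-yl)-6,8-bis(trimethylsilyloxy)-4,5-dihydro-1,3,2-benzodioxasilepin-7-yl](phenyl)methanone F13.
- A single treatment with HF·pyridine then strips the two trimethylsilyl groups and the di-tert-butylsilylene together, so the end game becomes an all-fluoride deprotection with no protic acid.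

Further compounds
F1 | step 5 | [2,4,6-tris(methoxymethoxy)phenyl](phenyl)methanone | COCOc1cc(OCOC)cc(OCOC)c1C(=O)c1ccccc1
F2 | step 5 | [3-iodo-2,4,6-tris(methoxymethoxy)phenyl](phenyl)methanone | COCOc1cc(OCOC)c(I)c(OCOC)c1C(=O)c1ccccc1
F3 | step 5 | [2,4,6-tris(methoxymethoxy)-3-(prop-2-en-1-yl)phenyl](phenyl)methanone | C=CCc1c(OCOC)cc(OCOC)c(C(=O)c2ccccc2)c1OCOC
F4 | step 5 | 2-[3-benzoyl-2,4,6-tris(methoxymethoxy)phenyl]acetaldehyde | O=CCc1c(OCOC)cc(OCOC)c(C(=O)c2ccccc2)c1OCOC
F5 | step 5 | 6-methylhepta-1,5-dien-2-yl trifluoromethanesulfonate | C=C(CCC=C(C)C)OS(=O)(=O)C(F)(F)F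
F6 | step 5 | racemic [3-(2-hydroxy-7-methyl-3-methylideneoct-6-en-1-yl)-2,4,6-tris(methoxymethoxy)phenyl](phenyl)methanone | C=C(CCC=C(C)C)C(O)Cc1c(OCOC)cc(OCOC)c(C(=O)c2ccccc2)c1OCOC
F7 | step 5 | 1-[3-benzoyl-2,4,6-tris(methoxymethoxy)phenyl]-7-methyl-3-methylideneoct-6-en-2-one | C=C(CCC=C(C)C)C(=O)Cc1c(OCOC)cc(OCOC)c(C(=O)c2ccccc2)c1OCOC
F8 | step 5 | {3-[(2R)-2-hydroxy-7-methyl-3-methylideneoct-6-en-1-yl]-2,4,6-tris(methoxymethoxy)phenyl}(phenyl)methanone | C=C(CCC=C(C)C)[C@H](O)Cc1c(OCOC)cc(OCOC)c(C(=O)c2ccccc2)c1OCOC
F9 | step 2 | 4-benzoyl-3,5-dihydroxyphenyl 4-methylbenzenesulfonate | Cc1ccc(cc1)S(=O)(=O)Oc1cc(O)c(C(=O)c2ccccc2)c(O)c1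
F10 | step 2 | 4-benzoyl-3,5-bis(methoxymethoxy)phenyl 4-methylbenzenesulfonate | Cc1ccc(cc1)S(=O)(=O)Oc1cc(OCOC)c(C(=O)c2ccccc2)c(OCOC)c1
F11 | step 2 | [4-hydroxy-2,6-bis(methoxymethoxy)phenyl](phenyl)methanone | COCOc1cc(O)cc(OCOC)c1C(=O)c1ccccc1
F12 | step 2 | [4-benzoyl-3,5-bis(methoxymethoxy)phenoxy]di-tert-butylsilyl trifluoromethanesulfonate | COCOc1cc(O[Si](OS(=O)(=O)C(F)(F)F)(C(C)(C)C)C(C)(C)C)cc(OCOC)c1C(=O)c1ccccc1
F13 | step 6 | [(4R)-2,2-di-tert-butyl-4-(6-methylhepta-1,5-dien-2-yl)-6,8-bis(trimethylsilyloxy)-4,5-dihydro-1,3,2-benzodioxasilepin-7-yl](phenyl)methanone | C=C(CCC=C(C)C)[C@H]1Cc2c(O[Si](C)(C)C)c(C(=O)c3ccccc3)c(O[Si](C)(C)C)cc2O[Si](C(C)(C)C)(C(C)(C)C)O1
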